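The route cuts both double bonds of the C12=C13–C14=C15 diene (numbering from the carboxyl carbon C1). This divides the target into a C1–C12 dioxolane aldehyde, a C13–C14 formyl ylide and a C15–C20 sulfone derived from leaf alcohol. One flask joins the three: Wittig homologation to the E-enal, then Julia–Kocienski olefination. The step exploits the 1,2-dioxolane ring, whose carbons C3 and C5 are fully substituted, so the O–O bond has no α-hydrogen for base to remove. It also exploits the C17=C18 Z-alkene, which arrives preformed. The precursor is the enantiopure (3R,5S) methyl ester carrying a 7-oxoheptyl chain on C5, made by peroxycarbenium–alkene annulation, chromatographic resolution and ozonolysis.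

Key step: step 9

Remark on the chemistry: the annulation is assumed to show little facial bias, so the route plans for a diastereomer separation followed by a resolution. Racemates are drawn as both enantiomers joined by a dot. All peroxides are handled on moderate scale behind a shield and are never distilled.

Step 1
Reactants: 1 dec-9-en-2-one
Product: 2 9,9-dimethoxydec-1-ene
Conditions: HC(OMe)3, MeOH, cat. p-TsOH·H2O, rt; Et3N quench
Reagents that add atoms: trimethyl orthoformate COC(OC)OC
Why: Acid-catalysed ketalisation, driven to completion by the orthoester as water scavenger, touches only the ketone because an isolated terminal alkene is inert to catalytic sulfonic acid at room temperature.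

Step 2
Reactants: 2 9,9-dimethoxydec-1-ene
Product: 3 9-hydroperoxy-9-methoxydec-1-ene (racemic)
Conditions: anhydrous H2O2 in Et2O (3 equiv), cat. camphorsulfonic acid, 0 °C; NaHCO3 quench
Reagents that add atoms: hydrogen peroxide OO
Why: Acid-catalysed perhydrolysis of a ketal exchanges one methoxy group through the oxocarbenium ion because H2O2 is the better nucleophile, low temperature and short contact hold the exchange at one group, and the new stereocentre is racemic and irrelevant since it is flattened again in step 4.

Step 3
Reactants: 3 9-hydroperoxy-9-methoxydec-1-ene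
Product: 4 triethyl[(2-methoxydec-9-en-2-yl)peroxy]silane (racemic)
Conditions: Et3SiCl, imidazole, DMF, 0 °C
Reagents that add atoms: chlorotriethylsilane CC[Si](Cl)(CC)CC
Why: Silylation of the hydroperoxide oxygen under mildly basic conditions keeps the acid-labile peroxy ketal intact and installs the silyl group that later departs when the ring closes.

Step 4
Reactants: 4 triethyl[(2-methoxydec-9-en-2-yl)peroxy]silane; 5 methyl 3-methylbut-3-enoate
Product: 6 rac-methyl 2-[(3R*,5S*)-3,5-dimethyl-5-(oct-7-en-1-yl)-1,2-dioxolan-3-yl]acetate (ring methyl groups trans)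
Conditions: 5 (3 equiv), SnCl4 (1 equiv), CH2Cl2, −78 → −40 °C; aq NaHCO3; silica gel separation of the ring diastereomers
Reagents that add atoms: none
Why: In this formal [3+2] annulation of a peroxycarbenium ion with an alkene, SnCl4 ionises the methoxy group, the 1,1-disubstituted alkene of 5 (far more nucleophilic than the monosubstituted chain alkene) attacks through its CH2 terminus to form C4–C5, and the silylperoxy oxygen traps the tertiary C3 cation with loss of silicon, so C3 and C5 are both set here without useful facial control and the isomer with trans ring methyl groups (assigned by NOE) is taken on as a racemate.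

Step 5
Reactants: 6 rac-methyl 2-[(3R*,5S*)-3,5-dimethyl-5-(oct-7-en-1-yl)-1,2-dioxolan-3-yl]acetate
Product: 7 methyl 2-[(3R,5S)-3,5-dimethyl-5-(oct-7-en-1-yl)-1,2-dioxolan-3-yl]acetate
Conditions: preparative HPLC, amylose tris(3,5-dimethylphenylcarbamate) on silica, hexane/i-PrOH, detection at 210 nm
Reagents that add atoms: none
Why: Chromatographic resolution on a chiral stationary phase parts the enantiomers without changing any bond, so the (3R,5S) configuration is selected rather than created, and it is assigned by vibrational circular dichroism against the calculated spectrum before material is carried on.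

Step 6
Reactants: 7 methyl 2-[(3R,5S)-3,5-dimethyl-5-(oct-7-en-1-yl)-1,2-dioxolan-3-yl]acetate
Product: 9 methyl 2-[(3R,5S)-3,5-dimethyl-5-(7-oxoheptyl)-1,2-dioxolan-3-yl]acetate, via secondary ozonide 8 (not isolated)
Conditions: O3, CH2Cl2, −78 °C, N2 purge; Me2S, −78 °C → rt
Reagents that add atoms: ozone [O-][O+]=O
Why: Ozonolysis with reductive work-up cleaves the only C=C bond, and dimethyl sulfide reduces the ozonide but not a hindered di-tertiary dialkyl peroxide, so the ring and both stereocentres stay untouched.

Step 7
Reactants: 10 (Z)-hex-3-en-1-ol; 11 1-phenyl-1H-tetrazole-5-thiol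
Product: 12 5-[(3Z)-hex-3-en-1-ylsulfanyl]-1-phenyl-1H-tetrazole
Conditions: PPh3, DIAD, THF, 0 °C → rt
Reagents that add atoms: none
Why: In this Mitsunobu thioetherification the acidic tetrazole thiol displaces the alkoxyphosphonium ion at the primary carbon in an SN2 step that leaves the remote Z-alkene untouched.

Step 8
Reactants: 12 5-[(3Z)-hex-3-en-1-ylsulfanyl]-1-phenyl-1H-tetrazole
Product: 13 5-[(3Z)-hex-3-en-1-ylsulfonyl]-1-phenyl-1H-tetrazole
Conditions: 30% aq H2O2, (NH4)6Mo7O24·4H2O (10 mol %), EtOH, 0 °C → rt
Reagents that add atoms: hydrogen peroxide OO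
Why: In this molybdate-catalysed oxidation of a sulfide to a sulfone the peroxomolybdate transfers oxygen to nucleophilic sulfur far faster than to an unactivated dialkyl alkene, so the Z-alkene survives where a peracid would epoxidise it.

Step 9
Reactants: 9 methyl 2-[(3R,5S)-3,5-dimethyl-5-(7-oxoheptyl)-1,2-dioxolan-3-yl]acetate; 14 (triphenylphosphoranylidene)acetaldehyde; 13 5-[(3Z)-hex-3-en-1-ylsulfonyl]-1-phenyl-1H-tetrazole
Product: 17 methyl 2-[(3R,5S)-3,5-dimethyl-5-[(7E,9E,12Z)-pentadeca-7,9,12-trien-1-yl]-1,2-dioxolan-3-yl]acetate, via E-enal 15 (not isolated), via potassium sulfonyl carbanion 16 (not isolated)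
Conditions: 14 (1.05 equiv), DME, 60 °C until 9 is consumed; cool to −55 °C; add by cannula 16 [from 13 (1.3 equiv), KN(SiMe3)2 (1.2 equiv), DME, −55 °C, 30 min]; −55 °C → rt; aq NH4Cl
Reagents that add atoms: none
Why: Ylide 14 and the C12 aldehyde combine through the dipole-minimised trans-oxaphosphetane, whose cycloreversion releases Ph3PO and the E-enal 15 (C12=C13); carbanion 16 then adds 1,2 to the C14 formyl group, the alkoxide moves the tetrazole from sulfur to oxygen (Smiles rearrangement), and the β-tetrazolyloxy sulfinate expels SO2 and phenyltetrazolate to create C14=C15. The closest known reaction types are the two-carbon Wittig homologation of aliphatic aldehydes with a formyl-stabilised ylide and the Julia–Kocienski olefination of enals with alkyl phenyltetrazolyl sulfones, so only the telescoping in one solvent and the neighbouring dioxolane are untried. No ring is closed and no stereocentre is made, and the quaternary centres C3 and C5 are spectators. E geometry is required twice: the stabilised ylide supplies it at C12=C13, while the potassium counter-ion in DME favours the open anti-selective addition and the allylic character of the adduct lets the elimination drain to the E-alkene at C14=C15. Single homologation is also needed, and it is secured by near-stoichiometric ylide, by the enal being a poorer electrophile than the saturated aldehyde, and by confirming full consumption of 9 before 16 is added so that the carbanion meets one aldehyde only. The substrate secures chemoselectivity because C3 and C5 bear no hydrogen, which rules out Kornblum–DeLaMare cleavage, because nothing in the flask (ylide, phosphine oxide, sulfonyl anion) reduces peroxides, and because the one base-sensitive site, C2–H of the β-peroxy ester, meets only the weakly basic carbanion 16 in the cold, the sulfone being kept in excess over KN(SiMe3)2.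

Step 10
Reactants: 17 methyl 2-[(3R,5S)-3,5-dimethyl-5-[(7E,9E,12Z)-pentadeca-7,9,12-trien-1-yl]-1,2-dioxolan-3-yl]acetate
Product: 19 2-[(3R,5S)-3,5-dimethyl-5-[(7E,9E,12Z)-pentadeca-7,9,12-trien-1-yl]-1,2-dioxolan-3-yl]acetic acid, via lithium carboxylate 18 (not isolated)
Conditions: LiOH (4 equiv), degassed THF/H2O 3:1, 0 °C → rt, dark; 1 M HCl to pH 4, 0 °C
Reagents that add atoms: lithium hydroxide [Li+].[OH-]
Why: In this saponification by acyl–oxygen cleavage hydroxide attacks the unhindered methyl ester carbonyl much faster than it can enolise C2, the carboxylate formed is inert to β-elimination of the peroxide, the quaternary C3 and C5 cannot epimerise, and exclusion of air and light protects the doubly allylic C16 methylene.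

Compound list
1 | dec-9-en-2-one | C=CCCCCCCC(C)=O | starting material
2 | 9,9-dimethoxydec-1-ene | C=CCCCCCCC(C)(OC)OC | intermediate
3 | 9-hydroperoxy-9-methoxydec-1-ene (racemic) | C=CCCCCCCC(C)(OC)OO | intermediate
4 | triethyl[(2-methoxydec-9-en-2-yl)peroxy]silane (racemic) | C=CCCCCCCC(C)(OC)OO[Si](CC)(CC)CC | intermediate
5 | methyl 3-methylbut-3-enoate | C=C(C)CC(=O)OC | starting material
6 | rac-methyl 2-[(3R*,5S*)-3,5-dimethyl-5-(oct-7-en-1-yl)-1,2-dioxolan-3-yl]acetate | C=CCCCCCC[C@@]1(C)C[C@](C)(CC(=O)OC)OO1.C=CCCCCCC[C@]1(C)C[C@@](C)(CC(=O)OC)OO1 | intermediate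
7 | methyl 2-[(3R,5S)-3,5-dimethyl-5-(oct-7-en-1-yl)-1,2-dioxolan-3-yl]acetate | C=CCCCCCC[C@@]1(C)C[C@](C)(CC(=O)OC)OO1 | intermediate
8 | methyl 2-[(3R,5S)-3,5-dimethyl-5-[6-(1,2,4-trioxolan-3-yl)hexyl]-1,2-dioxolan-3-yl]acetate (secondary ozonide, epimers at the trioxolane carbon) | C1OC(CCCCCC[C@@]2(C)C[C@](C)(CC(=O)OC)OO2)OO1 | intermediate
9 | methyl 2-[(3R,5S)-3,5-dimethyl-5-(7-oxoheptyl)-1,2-dioxolan-3-yl]acetate | O=CCCCCCC[C@@]1(C)C[C@](C)(CC(=O)OC)OO1 | intermediate
10 | (Z)-hex-3-en-1-ol | CC/C=C\CCO | starting material
11 | 1-phenyl-1H-tetrazole-5-thiol | Sc1nnnn1-c1ccccc1 | starting material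
12 | 5-[(3Z)-hex-3-en-1-ylsulfanyl]-1-phenyl-1H-tetrazole | CC/C=C\CCSc1nnnn1-c1ccccc1 | intermediate
13 | 5-[(3Z)-hex-3-en-1-ylsulfonyl]-1-phenyl-1H-tetrazole | CC/C=C\CCS(=O)(=O)c1nnnn1-c1ccccc1 | intermediate
14 | (triphenylphosphoranylidene)acetaldehyde | O=CC=P(c1ccccc1)(c1ccccc1)c1ccccc1 | starting material
15 | methyl 2-[(3R,5S)-3,5-dimethyl-5-[(7E)-9-oxonon-7-en-1-yl]-1,2-dioxolan-3-yl]acetate | O=C/C=C/CCCCCC[C@@]1(C)C[C@](C)(CC(=O)OC)OO1 | intermediate
16 | potassium (3Z)-1-[(1-phenyl-1H-tetrazol-5-yl)sulfonyl]hex-3-en-1-ide | CC/C=C\C[CH-]S(=O)(=O)c1nnnn1-c1ccccc1.[K+] | intermediate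
17 | methyl 2-[(3R,5S)-3,5-dimethyl-5-[(7E,9E,12Z)-pentadeca-7,9,12-trien-1-yl]-1,2-dioxolan-3-yl]acetate | CC/C=C\C/C=C/C=C/CCCCCC[C@@]1(C)C[C@](C)(CC(=O)OC)OO1 | intermediate
18 | lithium 2-[(3R,5S)-3,5-dimethyl-5-[(7E,9E,12Z)-pentadeca-7,9,12-trien-1-yl]-1,2-dioxolan-3-yl]acetate | CC/C=C\C/C=C/C=C/CCCCCC[C@@]1(C)C[C@](C)(CC(=O)[O-])OO1.[Li+] | intermediate
19 | 2-[(3R,5S)-3,5-dimethyl-5-[(7E,9E,12Z)-pentadeca-7,9,12-trien-1-yl]-1,2-dioxolan-3-yl]acetic acid | CC/C=C\C/C=C/C=C/CCCCCC[C@@]1(C)C[C@](C)(CC(=O)O)OO1 | target

Total step count: 10. Longest linear sequence: 8 steps (steps 1–6, 9 and 10). The sulfone branch (steps 7 and 8) runs in parallel.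

Steps most likely to fail

Step 9.
- What may go wrong:
  - Incomplete or double homologation in the Wittig stage would be carried into the sulfone stage.
  - E selectivity at C14=C15 may be eroded.
  - Deprotonation at C2 followed by β-elimination of the peroxide would open the ring.
  - Base may move the skipped alkene into conjugation.
- Fallback: the diene is made by forming the C13–C14 single bond between two alkenes of fixed geometry.
  - Setting out from 7, cross metathesis with vinylboronic acid pinacol ester (second-generation Hoveyda–Grubbs catalyst, CH2Cl2, 40 °C) should give the (E)-alkenyl pinacol boronate F1.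
  - In parallel, 10 is oxidised with Dess–Martin periodinane (NaHCO3-buffered CH2Cl2) to (Z)-hex-3-enal F2.
  - A Takai olefination (CrCl2, CHI3, THF, 0 °C), run on a fragment that holds no peroxide, converts F2 into (1E,4Z)-1-iodohepta-1,4-diene F3.
  - Suzuki–Miyaura coupling of the two (PdCl2(dppf), aq K3PO4, THF, rt; the chelating diphosphine leaves little free phosphine) comes back to the route at 17.

Step 4.
- What may go wrong:
  - The ester may sequester the Lewis acid.
  - The inductively deactivated alkene may attack sluggishly.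
  - The C3 cation may lose a proton instead of closing the ring.
  - The peroxy ketal may undergo acid-induced rearrangement.
- Fallback: the alkene is replaced by two much stronger silyl nucleophiles used in sequence.
  - Setting out from 4, a Mukaiyama-type addition of 2-(trimethylsilyloxy)propene to the same peroxycarbenium ion (SnCl4, CH2Cl2, −78 °C) gives 4-methyl-4-[(triethylsilyl)peroxy]dodec-11-en-2-one F4.
  - Acidic methanol (cat. p-TsOH, MeOH, rt) removes the silyl group, lets the hydroperoxide close onto the ketone and exchanges the hemiketal hydroxyl. This gives 3-methoxy-3,5-dimethyl-5-(oct-7-en-1-yl)-1,2-dioxolane F5.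
  - TiCl4-mediated displacement of the methoxy group by 1-methoxy-1-(trimethylsilyloxy)ethene (CH2Cl2, −78 °C) installs the C1–C2 arm at C3.
  - After separation of the ring diastereomers the sequence rejoins the route at 6.

Step 5.
- What may go wrong: a weakly functionalised aliphatic ester may be poorly discriminated on the chiral phase, and column loading may be low.
- Fallback: resolution through covalent diastereomers.
  - Setting out from 6, saponification (LiOH, THF/H2O) gives the racemic dioxolane acetic acid F6.
  - F6 is acylated onto (S)-4-benzyloxazolidin-2-one through its mixed pivalic anhydride (PivCl, Et3N, THF, −20 °C; then the oxazolidinone lithiated with n-BuLi, −78 °C).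
  - The acylation gives the imide of the (3R,5S) acid F7 and the imide of the (3S,5R) acid F8.
  - These are separated on silica gel or by crystallisation, with the known benzyl-bearing centre serving as internal reference for the configuration.
  - Non-basic methanolysis of the wanted imide (MeOH, cat. Sm(OTf)3, rt) returns to the route at 7.

Further compounds
F1 | step 9 | methyl 2-[(3R,5S)-3,5-dimethyl-5-[(7E)-8-(4,4,5,5-tetramethyl-1,3,2-dioxaborolan-2-yl)oct-7-en-1-yl]-1,2-dioxolan-3-yl]acetate | CC1(C)OB(/C=C/CCCCCC[C@@]2(C)C[C@](C)(CC(=O)OC)OO2)OC1(C)C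
F2 | step 9 | (Z)-hex-3-enal | CC/C=C\CC=O
F3 | step 9 | (1E,4Z)-1-iodohepta-1,4-diene | CC/C=C\C/C=C/I
F4 | step 4 | 4-methyl-4-[(triethylsilyl)peroxy]dodec-11-en-2-one (racemic) | C=CCCCCCCC(C)(CC(C)=O)OO[Si](CC)(CC)CC
F5 | step 4 | 3-methoxy-3,5-dimethyl-5-(oct-7-en-1-yl)-1,2-dioxolane (mixture of stereoisomers) | C=CCCCCCCC1(C)CC(C)(OC)OO1
F6 | step 5 | rac-2-[(3R*,5S*)-3,5-dimethyl-5-(oct-7-en-1-yl)-1,2-dioxolan-3-yl]acetic acid | C=CCCCCCC[C@@]1(C)C[C@](C)(CC(=O)O)OO1.C=CCCCCCC[C@]1(C)C[C@@](C)(CC(=O)O)OO1
F7 | step 5 | (4S)-4-benzyl-3-{2-[(3R,5S)-3,5-dimethyl-5-(oct-7-en-1-yl)-1,2-dioxolan-3-yl]acetyl}-1,3-oxazolidin-2-one | C=CCCCCCC[C@@]1(C)C[C@](C)(CC(=O)N2C(=O)OC[C@@H]2Cc3ccccc3)OO1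
F8 | step 5 | (4S)-4-benzyl-3-{2-[(3S,5R)-3,5-dimethyl-5-(oct-7-en-1-yl)-1,2-dioxolan-3-yl]acetyl}-1,3-oxazolidin-2-one | C=CCCCCCC[C@]1(C)C[C@@](C)(CC(=O)N2C(=O)OC[C@@H]2Cc3ccccc3)OO1
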